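# Design of a synthesis of the daucane epoxy tetrol 6-isovalerate 27

## The problem

The target 27 is the 6-isovalerate of a daucane tetrol epoxide: a cyclopentane (C1–C5) trans-fused to a cycloheptane (C1, C5–C10). C1 is the methyl-bearing fusion carbon, C4 the isopropyl carbinol, C5 the fusion CH, C6 the ester carbon, C8 the spiro-epoxide carbon with C14 as its CH2, and C9/C10 the diol carbons. Throughout, β is the face of the C1 methyl group and α the opposite face.

Seven contiguous stereocentres must be set. Two are fully substituted carbons on the five-membered ring (quaternary C1, tertiary carbinol C4) and one is the spiro-epoxide carbon C8. The C1 methyl and the C4 hydroxyl lie on the β face, while H-5 and the four oxygens on the seven-membered ring (C6, C8, C9, C10) lie on the α face.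

The control elements are therefore limited. The C4 hydroxyl can direct reagents only to the β face of C5/C6. The pseudo-axial C1 methyl sends reagents at C9 and C10 to the α face. The C10 hydroxyl can deliver hydride to C9, and the C9 hydroxyl can direct epoxidation of a C8=C14 alkene.

Three groups will not survive rough treatment: the spiro epoxide flanked by a cis-diol (acid, Lewis acid, base-induced epoxide migration), the isovalerate (hydride, alkoxide), and the C4 carbinol. The last is allylic or β to a carbonyl in most intermediates and is open to ionisation, retro-aldol cleavage and semipinacol shift. The epoxide is therefore made last and the ester late.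

The feature that opens the synthesis is how the seven-membered ring divides. C1–C5–C6–C7 can be a 1,3-diene on an intact cyclopentene. C8–C9–C10, with oxygen at C9 and the extra carbon C14 on C8, is the pattern of a 2-oxygenated vinylcarbenoid ester. A (4+3) union of the two builds the ring, the quaternary carbon C1 and the C8/C9 substitution pattern in one operation.

## Retrosynthesis

**Epoxide last (27 to 26).** The C8–O and C14–O bonds of 27 are cut, giving the 8(14)-ene 26 with free hydroxyls at C9 and C10. The neighbouring cut, methylene transfer to a C8 ketone, would have to choose a ketone face unaided. In 26 the allylic 9α-hydroxyl places the oxygen on its own face. The cut also keeps the sensitive epoxy diol out of every earlier step. 26 has one ring and one stereocentre fewer. The forward reaction must epoxidise a 1,1-disubstituted alkene syn to the C9 hydroxyl without touching the ester.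

**Ester and diol mask (26 to 25 to 24).** The acyl–O6 bond is cut. The three secondary hydroxyls at C6, C9 and C10 cannot be told apart by an acylating agent, so the 9,10-diol is carried as the cyclic carbonate (25, 24). The tertiary C4 hydroxyl needs no mask. The carbonate costs no protection step, because it is the form in which the cis-diol is made. The forward steps need acylation of a hindered secondary alcohol and then methanolysis of a strained five-membered carbonate beside a hindered ester.

**C5 and C6 (24 to 20).** The C6–O and C5–H bonds are traced to the C5=C6 alkene of 20 through ketone 23, alcohol 22 and epoxide 21.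
- A one-step syn addition of H and OH would be shorter. It is not used because the two alkene faces are not clearly differentiated (methyl and oxygen on β; isopropyl and the folded seven-membered ring on α), and the only director, the C4 hydroxyl, points to β, which is wrong for both new atoms.
- A Lewis-acid rearrangement of epoxide 21 directly to ketone 23 (hydride shift from C6 to C5) would save a step. It is not relied on because the C4 carbinol sits next to the tertiary epoxide carbon with its isopropyl group antiperiplanar to the C5–O bond, the ideal arrangement for a semipinacol shift.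
- The chosen sequence uses the director for what it can do (β-epoxide 21). The C5–O bond is then cleaved homolytically and the C5 radical quenched from the α face (22). C6 is inverted by oxidation (23) and hydride delivery from the C4 hydroxyl (24).

Compound 20 has two stereocentres fewer than 24.

**The 9α,10α-diol (20 to 15).** The C9–O and C10–O bonds are addressed through carbonate 19 (silyl ether of 20), vinyl epoxide 18, trans-diol 17, hydroxy ketone 16 and enone 15.
- The C10 oxygen is introduced as an electrophile on the enolate of 15, anti to the C1 methyl.
- Direct reduction of the C9 ketone cannot give the cis-diol. Both the pseudo-axial C1 methyl (1,3 to C9) and delivery from the 10α-hydroxyl send hydride to the α face, which gives the 9β-alcohol 17.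
- That predictable outcome is used. Closure of 17 to the α-epoxide 18 inverts C9, and palladium-catalysed carboxylative opening of the vinyl epoxide re-forms the C9–O bond with net retention, giving the cis-carbonate 19.
- Dihydroxylation of a C9=C10 alkene would also give the cis-diol, but it would discard the C9 oxygen that the key step delivers and cost more steps.

**Enone from the vinylogous ester (15 to 13).** The C8=C14 alkene and C9 ketone of 15 are traced to the C8 ester and C9 silyl enol ether of 13 through allylic alcohol 14. Hydride reduction followed by acid-induced loss of water and silanol is a carbonyl transposition of the Stork–Danheiser type. It turns the ester carbon into C14 and unmasks the ketone, so no carbon is added or removed.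

**Key disconnection (13 to 8 and 11).** The C7–C8 and C1–C10 bonds of 13 are cut, with cis-divinylcyclopropane 12 as the link between diene 8 and siloxyvinyl diazoester 11.
- A Diels–Alder/ring-expansion route would need an extra carbon-insertion step and would not place oxygen at C9.
- A (5+2) route lacks C14.
- The vinylcarbenoid route delivers all fifteen skeletal carbons, the quaternary C1, oxygen at C9 and C14, and a C5=C6 alkene next to the C4 director.

The precursors are a monocyclic diene with one stereocentre and an achiral diazo compound. The forward reaction must attack only the terminal alkene of 8, on one face, under control of a chiral dirhodium tetracarboxylate, and relay that choice to C1 through the boat Cope transition state.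

**Diene (8 to 1).** The vinyl group of 8 comes from enal 5 and phosphonium salt 6 (C6=C7 cut). Enal 5 comes from keto aldehyde 4 by intramolecular aldol condensation (C1=C5 cut), and 4 from the silyl ether 2 of (S)-terpinen-4-ol 1 by ozonolysis. The ring contraction keeps the C4 stereocentre of the chiral pool and puts the methyl group on C1. The alcohol is silylated first, because a free β-hydroxy aldehyde would be open to retro-aldol cleavage and dehydration under the amine catalyst.

**Diazo component (11 to 9).** Compound 11 is the enol silyl ether of diazo ketoester 10, made by diazo transfer to methyl acetoacetate 9.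

## Roads not taken

**Alternative 1: ring shift of a decalin.** The cut is C1–C5, re-drawn as C1–C6. The trans-fused ketone A1 would arise from the cis-decalin hydroxy mesylate A2, itself derived from (S)-Wieland–Miescher ketone A3. An aluminium Lewis acid would promote a semipinacol 1,2-shift of C1 from the carbinol carbon C6 to the mesylate carbon C5.
- Merits: the starting material is cheap, and the shift is stereospecific. It fixes the trans ring fusion with certainty, gives C6 as a ketone and leaves C10 oxidised. On ring-fusion control it is better than the chosen plan, which sets C5 in a radical step, and it needs no diazo compound or chiral rhodium catalyst.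
- Weak points: A1 lacks the isopropyl group, so the tertiary carbinol must come from addition to a hindered, enolisable C4 ketone next to the ring fusion. C7–C9 are bare methylenes, so C14 and the C9 oxygen must be introduced by several transpositions starting from C10. Hydride reduction of the C10 ketone would come anti to the C1 methyl and give the 10β-alcohol, the wrong epimer.
- Comparison: the chosen plan sets against the safer ring fusion a key-step product that already holds every skeletal carbon, the C4 carbinol from the chiral pool, and oxygen at C9 and C14.

**Alternative 2: rhodium-catalysed (5+2) cycloaddition.** The cuts are C1–C5 and C6–C7. Diene A4 would arise from the alkyne-tethered siloxy vinylcyclopropane A5 under a monovalent rhodium carbonyl catalyst.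
- Merits: the step is an isomerisation, closes both rings at once and needs no diazo compound. The enol ether of A4 is the C9=C10 regioisomer, so C10 could be oxidised directly; that is better than the chosen plan, which must pass through an enone. The C5=C6 alkene is in the same place, so the C5/C6 endgame would be the same.
- Weak points: C1 must be formed from a trisubstituted alkene terminus, where such cycloadditions are slow. Its configuration relies on relay from C4 across a flexible tether with similar-sized groups. The tertiary propargylic carbinol of A5 must be made enantioselectively, not taken from the chiral pool. C14 is missing and would have to be added at C8 in competition with C10.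
- Comparison: the chosen plan sets against the better atom economy a catalyst-controlled C1, a chiral-pool C4 and the delivery of C14 in the key step.

**Alternative 3: late chromium-mediated ring closure.** The cut is C8–C9. The allylic alcohol A6 would arise from bromo aldehyde A7 by a Nozaki–Hiyama–Kishi reaction (divalent chromium with catalytic nickel).
- Merits: ring closure gives the 8(14)-en-9-ol needed for the final directed epoxidation, with C6 and C10 oxygens already in place and differentiated. The endgame would be shorter than in the chosen plan, and no late C5/C6 work is needed.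
- Weak points: five stereocentres (C1, C4, C5, C6, C10) must be assembled on an open cyclopentane with two side chains, including the quaternary C1 beside the C10 carbinol; this means a long linear sequence.
- Comparison: the chosen plan sets against the shorter endgame an early ring formation and stereocentres set on a rigid bicycle by directed reactions.

Key step: step 7

Assumption: Rh2(S-PTAD)4 is taken to be the catalyst antipode whose carbenoid attacks the vinyl face leading to 12 and so to the 1β-methyl series; if the sense of induction is the opposite, Rh2(R-PTAD)4 takes its place and nothing else changes.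

## Route

Step 1
Reactants: 1 (S)-(+)-terpinen-4-ol
Product: 2 (S)-triethyl[(1-isopropyl-4-methylcyclohex-3-en-1-yl)oxy]silane
Conditions: Et3SiOTf, 2,6-lutidine, CH2Cl2, 0 °C
Reagents that add atoms: triethylsilyl trifluoromethanesulfonate, CC[Si](CC)(CC)OS(=O)(=O)C(F)(F)F
Why: Silylation of a hindered tertiary alcohol with a silyl triflate; the ether blocks retro-aldol cleavage and elimination of the β-oxygenated aldehyde in steps 2 and 3 and O–H insertion in step 7, and the stereocentre is not touched.

Step 2
Reactants: 2 (S)-triethyl[(1-isopropyl-4-methylcyclohex-3-en-1-yl)oxy]silane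
Product: 4 (S)-3-isopropyl-6-oxo-3-(triethylsilyloxy)heptanal, via secondary ozonide 3 (not isolated)
Conditions: O3, CH2Cl2, −78 °C; then Me2S, −78 °C to rt
Reagents that add atoms: ozone, [O-][O+]=O
Why: Ozonolysis of the only alkene with reductive work-up of the ozonide gives the methyl ketone and the aldehyde; silyl ethers are inert to ozone and the quaternary stereocentre cannot epimerise.

Step 3
Reactants: 4 (S)-3-isopropyl-6-oxo-3-(triethylsilyloxy)heptanal
Product: 5 (R)-5-isopropyl-2-methyl-5-(triethylsilyloxy)cyclopent-1-ene-1-carbaldehyde
Conditions: piperidine (cat.), AcOH (cat.), toluene, 60 °C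
Reagents that add atoms: none
Why: Amine-catalysed intramolecular aldol condensation: the enamine of the aldehyde attacks the methyl ketone to close the five-membered ring and dehydration gives the conjugated tetrasubstituted enal, the known ring contraction of cyclohexene-derived 6-oxoheptanals; the descriptor changes from S to R only because the ring sp2 carbon now outranks isopropyl.

Step 4
Reactants: 5 (R)-5-isopropyl-2-methyl-5-(triethylsilyloxy)cyclopent-1-ene-1-carbaldehyde; 6 methyltriphenylphosphonium bromide
Product: 8 (R)-triethyl[(1-isopropyl-3-methyl-2-vinylcyclopent-2-en-1-yl)oxy]silane, via methylenetriphenylphosphorane 7 (not isolated)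
Conditions: 6, KOt-Bu, THF, 0 °C; then 5, 0 °C to rt
Reagents that add atoms: none
Why: Wittig methylenation of an enal with the unstabilised ylide made in the flask; the small ylide reaches the hindered aldehyde and the product is the 1,3-diene with a terminal and a tetrasubstituted alkene.

Step 5
Reactants: 9 methyl acetoacetate
Product: 10 methyl 2-diazo-3-oxobutanoate
Conditions: 4-acetamidobenzenesulfonyl azide, Et3N, MeCN, 0 °C to rt
Reagents that add atoms: 4-acetamidobenzenesulfonyl azide, CC(=O)Nc1ccc(cc1)S(=O)(=O)N=[N+]=[N-]
Why: Regitz diazo transfer to an active methylene compound.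

Step 6
Reactants: 10 methyl 2-diazo-3-oxobutanoate
Product: 11 methyl 3-(tert-butyldimethylsilyloxy)-2-diazobut-3-enoate
Conditions: t-BuMe2SiOTf, Et3N, CH2Cl2, 0 °C
Reagents that add atoms: tert-butyldimethylsilyl trifluoromethanesulfonate, CC(C)(C)[Si](C)(C)OS(=O)(=O)C(F)(F)F
Why: Soft enolisation and O-silylation of the acetyl group gives the siloxyvinyl diazoacetate, the standard precursor of 2-siloxyvinyl carbenoids; the diazo group is untouched.

Step 7
Reactants: 8 (R)-triethyl[(1-isopropyl-3-methyl-2-vinylcyclopent-2-en-1-yl)oxy]silane; 11 methyl 3-(tert-butyldimethylsilyloxy)-2-diazobut-3-enoate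
Product: 13 methyl 9-(tert-butyldimethylsilyloxy)-4β-(triethylsilyloxy)dauca-5,8-dien-14-oate, via cis-divinylcyclopropane 12 (not isolated)
Conditions: Rh2(S-PTAD)4 (1 mol %), slow addition of 11, hexanes, −26 °C to rt; then 60 °C
Reagents that add atoms: none
Why: The dirhodium catalyst converts 11 into a donor/acceptor siloxyvinyl carbenoid with loss of N2, and this adds to the terminal CH2 end of the vinyl group of 8 in a concerted, asynchronous cyclopropanation (C7–C8 and C6–C8 form) to give 12 with the siloxyvinyl group cis to the cyclopentenyl group, as donor/acceptor carbenoids do. The cis-divinylcyclopropane then undergoes a Cope rearrangement through the boat transition state, in which C1–C10 forms, C6–C8 breaks and the C5=C6 and C8=C9 alkenes appear. The closest known reaction type is the rhodium-catalysed tandem cyclopropanation/Cope rearrangement (formal (4+3) cycloaddition) of siloxyvinyl diazoacetates with 1,3-dienes, which has been used with ring-alkene termini to make quaternary carbons. The seven-membered ring is closed by the [3,3]-sigmatropic ring enlargement of the three-membered ring, not by a polar cyclisation. The one new stereocentre, C1, is set by chirality transfer: the catalyst fixes C6 and C8 of 12 by choosing the face of the vinyl group, and in the boat transition state C10 can then reach only the α face of C1 (the isopropyl side), which leaves the methyl group β, syn to the C4 silyloxy group. Site selectivity is secured because the tetrasubstituted ring alkene is inert to this bulky carbenoid, O–H insertion is excluded by the silyl ether, and the hydrocarbon solvent suppresses reaction at the vinylogous carbenoid position. Gentle warming completes the Cope step, which is slowed by the fully substituted C1 terminus.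

Step 8
Reactants: 13 methyl 9-(tert-butyldimethylsilyloxy)-4β-(triethylsilyloxy)dauca-5,8-dien-14-oate
Product: 15 4β-(triethylsilyloxy)dauca-5,8(14)-dien-9-one, via allylic alcohol 14 (not isolated)
Conditions: i-Bu2AlH, CH2Cl2, −78 °C; then 1 M HCl, THF, 0 °C
Reagents that add atoms: none
Why: Hydride reduces the vinylogous silyl carbonate ester to allylic alcohol 14, and dilute acid then removes water and the silyl group through the siloxyallyl cation to give the α-methylene ketone, a Stork–Danheiser-type transposition; brief cold acid spares the tertiary triethylsilyl ether.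

Step 9
Reactants: 15 4β-(triethylsilyloxy)dauca-5,8(14)-dien-9-one
Product: 16 10α-hydroxy-4β-(triethylsilyloxy)dauca-5,8(14)-dien-9-one
Conditions: KN(SiMe3)2, THF, −78 °C; 2-(phenylsulfonyl)-3-phenyloxaziridine; then AcOH
Reagents that add atoms: 2-(phenylsulfonyl)-3-phenyloxaziridine, O=S(=O)(c1ccccc1)N1OC1c1ccccc1
Why: C10 is the only enolisable position of the α-methylene ketone, and the cross-conjugated enolate is hydroxylated by the N-sulfonyloxaziridine (enolate oxidation); the pseudo-axial C1 methyl group covers the β face of C10, so oxygen enters from the α face.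

Step 10
Reactants: 16 10α-hydroxy-4β-(triethylsilyloxy)dauca-5,8(14)-dien-9-one
Product: 17 4β-(triethylsilyloxy)dauca-5,8(14)-diene-9β,10α-diol
Conditions: Me4NBH(OAc)3, MeCN/AcOH, −20 °C
Reagents that add atoms: none
Why: Evans–Saksena reduction: the C10 hydroxyl binds the acetoxyborohydride and delivers hydride to the α face of the C9 carbonyl (1,2-addition), the face that is also open sterically, so the trans-diol with the 9β-hydroxyl is expected.

Step 11
Reactants: 17 4β-(triethylsilyloxy)dauca-5,8(14)-diene-9β,10α-diol
Product: 18 9α,10α-epoxy-4β-(triethylsilyloxy)dauca-5,8(14)-diene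
Conditions: PPh3, DIAD, THF, 0 °C to 40 °C
Reagents that add atoms: none
Why: Mitsunobu cyclodehydration of a trans-1,2-diol: the less hindered allylic C9 hydroxyl becomes the oxyphosphonium leaving group and the C10 oxygen displaces it with inversion (SN2, three-membered ring closure), which puts the epoxide on the α face; displacement at the neopentyl C10 is not expected to compete.

Step 12
Reactants: 18 9α,10α-epoxy-4β-(triethylsilyloxy)dauca-5,8(14)-diene
Product: 19 4β-(triethylsilyloxy)dauca-5,8(14)-diene-9α,10α-diyl carbonate
Conditions: Pd(PPh3)4 (5 mol %), CO2 (1 atm), THF, 0 °C to rt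
Reagents that add atoms: carbon dioxide, O=C=O
Why: Zerovalent palladium ionises the vinyl epoxide with inversion at C9 (metal on the β face), the C10 alkoxide takes up CO2, and the carbonate oxygen closes the five-membered ring on the near allyl terminus anti to palladium, so C9–O is re-formed on the α face with net retention; this is the known palladium-catalysed carboxylation of vinyl epoxides to cis-vinyl carbonates.

Step 13
Reactants: 19 4β-(triethylsilyloxy)dauca-5,8(14)-diene-9α,10α-diyl carbonate
Product: 20 4β-hydroxydauca-5,8(14)-diene-9α,10α-diyl carbonate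
Conditions: HF·pyridine, pyridine, THF, 0 °C to rt
Reagents that add atoms: none
Why: Fluoride-mediated cleavage of the tertiary triethylsilyl ether under buffered conditions that do not ionise the tertiary allylic alcohol and leave the cyclic carbonate intact.

Step 14
Reactants: 20 4β-hydroxydauca-5,8(14)-diene-9α,10α-diyl carbonate
Product: 21 5β,6β-epoxy-4β-hydroxydauc-8(14)-ene-9α,10α-diyl carbonate
Conditions: VO(acac)2 (5 mol %), t-BuOOH, CH2Cl2, 0 °C
Reagents that add atoms: tert-butyl hydroperoxide, CC(C)(C)OO
Why: Vanadium-catalysed hydroxyl-directed epoxidation: the C4 hydroxyl delivers oxygen to the β face of the C5=C6 alkene; the C8=C14 alkene has no free allylic hydroxyl and should react far more slowly.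

Step 15
Reactants: 21 5β,6β-epoxy-4β-hydroxydauc-8(14)-ene-9α,10α-diyl carbonate
Product: 22 4β,6β-dihydroxy-5αH-dauc-8(14)-ene-9α,10α-diyl carbonate
Conditions: Cp2TiCl2, Zn, 1,4-cyclohexadiene, THF, rt; then 1 M HCl
Reagents that add atoms: none
Why: Titanocene-mediated reductive epoxide opening: Cp2TiCl (trivalent titanium) cleaves the C5–O bond to the tertiary C5 radical, which takes a hydrogen atom from 1,4-cyclohexadiene on the α face, opposite the bulky titanium alkoxide at C6, the C4 oxygen and the C1 methyl group, and so sets the trans ring fusion; no carbocation is formed, so the semipinacol shift is avoided.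

Step 16
Reactants: 22 4β,6β-dihydroxy-5αH-dauc-8(14)-ene-9α,10α-diyl carbonate
Product: 23 4β-hydroxy-6-oxo-5αH-dauc-8(14)-ene-9α,10α-diyl carbonate
Conditions: Dess–Martin periodinane, CH2Cl2, rt
Reagents that add atoms: none
Why: Dess–Martin oxidation of the only secondary alcohol under near-neutral conditions, which should not enolise C5 or cleave the β-hydroxy ketone.

Step 17
Reactants: 23 4β-hydroxy-6-oxo-5αH-dauc-8(14)-ene-9α,10α-diyl carbonate
Product: 24 4β,6α-dihydroxy-5αH-dauc-8(14)-ene-9α,10α-diyl carbonate
Conditions: Me4NBH(OAc)3, MeCN/AcOH, −20 °C
Reagents that add atoms: none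
Why: Evans–Saksena anti-selective reduction of a β-hydroxy ketone: hydride is delivered from boron bound to the 4β-hydroxyl through a six-membered transition state to the β face of C6, giving the 6α-alcohol; an undirected hydride would be hindered on that face by the axial C1 methyl group.

Step 18
Reactants: 24 4β,6α-dihydroxy-5αH-dauc-8(14)-ene-9α,10α-diyl carbonate
Product: 25 4β-hydroxy-6α-(3-methylbutanoyloxy)-5αH-dauc-8(14)-ene-9α,10α-diyl carbonate
Conditions: 3-methylbutanoyl chloride, pyridine, DMAP (cat.), CH2Cl2, 0 °C to rt
Reagents that add atoms: 3-methylbutanoyl chloride, CC(C)CC(=O)Cl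
Why: Nucleophile-catalysed acylation of the only free secondary hydroxyl; the tertiary C4 hydroxyl does not react under these conditions.

Step 19
Reactants: 25 4β-hydroxy-6α-(3-methylbutanoyloxy)-5αH-dauc-8(14)-ene-9α,10α-diyl carbonate
Product: 26 5αH-dauc-8(14)-ene-4β,6α,9α,10α-tetrol 6-(3-methylbutanoate)
Conditions: K2CO3 (cat.), MeOH, 0 °C
Reagents that add atoms: none
Why: Base-catalysed methanolysis of the strained five-membered carbonate, which is far more electrophilic than the β-branched ester of a hindered secondary alcohol; short reaction time at low temperature should keep the isovalerate.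

Step 20
Reactants: 26 5αH-dauc-8(14)-ene-4β,6α,9α,10α-tetrol 6-(3-methylbutanoate)
Product: 27 8α,14-epoxy-5αH-daucane-4β,6α,9α,10α-tetrol 6-(3-methylbutanoate)
Conditions: VO(acac)2 (5 mol %), t-BuOOH, CH2Cl2, 0 °C
Reagents that add atoms: tert-butyl hydroperoxide, CC(C)(C)OO
Why: Vanadium-catalysed hydroxyl-directed epoxidation of the exocyclic allylic alcohol: the 9α-hydroxyl, supported by the homoallylic 10α-hydroxyl on the same face, delivers oxygen to the α face of C8=C14, which sets the spiro centre with the epoxide oxygen syn to the C9 hydroxyl.

## Compound list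

1 | (S)-(+)-terpinen-4-ol, (S)-1-isopropyl-4-methylcyclohex-3-en-1-ol | CC1=CC[C@](O)(C(C)C)CC1 | starting material
2 | (S)-triethyl[(1-isopropyl-4-methylcyclohex-3-en-1-yl)oxy]silane | CC1=CC[C@](O[Si](CC)(CC)CC)(C(C)C)CC1 | intermediate
3 | secondary ozonide of 2, 4-isopropyl-1-methyl-4-(triethylsilyloxy)-7,8,9-trioxabicyclo[4.2.1]nonane (C4 as in 2; bridgehead carbons not controlled) | CC12CC[C@@](O[Si](CC)(CC)CC)(C(C)C)CC(OO1)O2 | intermediate (not isolated)
4 | (S)-3-isopropyl-6-oxo-3-(triethylsilyloxy)heptanal | CC(=O)CC[C@@](O[Si](CC)(CC)CC)(C(C)C)CC=O | intermediate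
5 | (R)-5-isopropyl-2-methyl-5-(triethylsilyloxy)cyclopent-1-ene-1-carbaldehyde | O=CC1=C(C)CC[C@@]1(O[Si](CC)(CC)CC)C(C)C | intermediate
6 | methyltriphenylphosphonium bromide | [Br-].C[P+](c1ccccc1)(c1ccccc1)c1ccccc1 | starting material
7 | methylenetriphenylphosphorane | C=P(c1ccccc1)(c1ccccc1)c1ccccc1 | intermediate (not isolated)
8 | (R)-triethyl[(1-isopropyl-3-methyl-2-vinylcyclopent-2-en-1-yl)oxy]silane | C=CC1=C(C)CC[C@@]1(O[Si](CC)(CC)CC)C(C)C | intermediate
9 | methyl acetoacetate | COC(=O)CC(C)=O | starting material
10 | methyl 2-diazo-3-oxobutanoate | COC(=O)C(=[N+]=[N-])C(C)=O | intermediate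
11 | methyl 3-(tert-butyldimethylsilyloxy)-2-diazobut-3-enoate | C=C(O[Si](C)(C)C(C)(C)C)C(=[N+]=[N-])C(=O)OC | intermediate
12 | cis-divinylcyclopropane, methyl (1R,2S)-1-[1-(tert-butyldimethylsilyloxy)vinyl]-2-[(R)-5-isopropyl-2-methyl-5-(triethylsilyloxy)cyclopent-1-en-1-yl]cyclopropane-1-carboxylate (siloxyvinyl cis to cyclopentenyl) | COC(=O)[C@]1(C(=C)O[Si](C)(C)C(C)(C)C)C[C@H]1C1=C(C)CC[C@@]1(O[Si](CC)(CC)CC)C(C)C | intermediate (not isolated)
13 | methyl 9-(tert-butyldimethylsilyloxy)-4β-(triethylsilyloxy)dauca-5,8-dien-14-oate (bicyclo[5.3.0]decadiene with C8 ester, C9 silyl enol ether, C5=C6 alkene, 1β-methyl) | COC(=O)C1=C(O[Si](C)(C)C(C)(C)C)C[C@@]2(C)CC[C@@](O[Si](CC)(CC)CC)(C(C)C)C2=CC1 | intermediate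
14 | 9-(tert-butyldimethylsilyloxy)-4β-(triethylsilyloxy)dauca-5,8-dien-14-ol | OCC1=C(O[Si](C)(C)C(C)(C)C)C[C@@]2(C)CC[C@@](O[Si](CC)(CC)CC)(C(C)C)C2=CC1 | intermediate (not isolated)
15 | 4β-(triethylsilyloxy)dauca-5,8(14)-dien-9-one | C=C1C(=O)C[C@@]2(C)CC[C@@](O[Si](CC)(CC)CC)(C(C)C)C2=CC1 | intermediate
16 | 10α-hydroxy-4β-(triethylsilyloxy)dauca-5,8(14)-dien-9-one | C=C1C(=O)[C@@H](O)[C@@]2(C)CC[C@@](O[Si](CC)(CC)CC)(C(C)C)C2=CC1 | intermediate
17 | 4β-(triethylsilyloxy)dauca-5,8(14)-diene-9β,10α-diol | C=C1[C@H](O)[C@@H](O)[C@@]2(C)CC[C@@](O[Si](CC)(CC)CC)(C(C)C)C2=CC1 | intermediate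
18 | 9α,10α-epoxy-4β-(triethylsilyloxy)dauca-5,8(14)-diene | C=C1[C@H]2O[C@H]2[C@@]3(C)CC[C@@](O[Si](CC)(CC)CC)(C(C)C)C3=CC1 | intermediate
19 | 4β-(triethylsilyloxy)dauca-5,8(14)-diene-9α,10α-diyl carbonate | C=C1[C@H]2OC(=O)O[C@H]2[C@@]3(C)CC[C@@](O[Si](CC)(CC)CC)(C(C)C)C3=CC1 | intermediate
20 | 4β-hydroxydauca-5,8(14)-diene-9α,10α-diyl carbonate | C=C1[C@H]2OC(=O)O[C@H]2[C@@]3(C)CC[C@@](O)(C(C)C)C3=CC1 | intermediate
21 | 5β,6β-epoxy-4β-hydroxydauc-8(14)-ene-9α,10α-diyl carbonate | C=C1[C@H]2OC(=O)O[C@H]2[C@@]3(C)CC[C@@](O)(C(C)C)[C@]34O[C@@H]4C1 | intermediate
22 | 4β,6β-dihydroxy-5αH-dauc-8(14)-ene-9α,10α-diyl carbonate | C=C1[C@H]2OC(=O)O[C@H]2[C@@]3(C)CC[C@@](O)(C(C)C)[C@@H]3[C@H](O)C1 | intermediate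
23 | 4β-hydroxy-6-oxo-5αH-dauc-8(14)-ene-9α,10α-diyl carbonate | C=C1[C@H]2OC(=O)O[C@H]2[C@@]3(C)CC[C@@](O)(C(C)C)[C@@H]3C(=O)C1 | intermediate
24 | 4β,6α-dihydroxy-5αH-dauc-8(14)-ene-9α,10α-diyl carbonate | C=C1[C@H]2OC(=O)O[C@H]2[C@@]3(C)CC[C@@](O)(C(C)C)[C@@H]3[C@@H](O)C1 | intermediate
25 | 4β-hydroxy-6α-(3-methylbutanoyloxy)-5αH-dauc-8(14)-ene-9α,10α-diyl carbonate | C=C1[C@H]2OC(=O)O[C@H]2[C@@]3(C)CC[C@@](O)(C(C)C)[C@@H]3[C@@H](OC(=O)CC(C)C)C1 | intermediate
26 | 5αH-dauc-8(14)-ene-4β,6α,9α,10α-tetrol 6-(3-methylbutanoate) | C=C1[C@@H](O)[C@@H](O)[C@@]2(C)CC[C@@](O)(C(C)C)[C@@H]2[C@@H](OC(=O)CC(C)C)C1 | intermediate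
27 | 8α,14-epoxy-5αH-daucane-4β,6α,9α,10α-tetrol 6-(3-methylbutanoate) (epoxide oxygen on the α face) | CC(C)CC(=O)O[C@H]1C[C@]2(CO2)[C@@H](O)[C@@H](O)[C@@]2(C)CC[C@@](O)(C(C)C)[C@H]12 | target

## Step count and least certain steps

Total step count: 20. Longest linear sequence: 18 steps (steps 1–4 and 7–20 from 1); steps 5 and 6 are the two-step branch to 11.

**Step 7 (key step).** The most likely failures are incomplete face selection by the catalyst on a diene whose only stereocentre is remote (C1 epimers after the Cope step), competing allylic C–H insertion, and a slow Cope step at the fully substituted C1 terminus. The fallback builds the same divinylcyclopropane stepwise. It sets out from 8 and 10. Rh2(OAc)4-catalysed cyclopropanation of the terminal alkene of 8 with the acceptor/acceptor carbenoid from 10 would give the cyclopropyl methyl ketone F1, which is stable and can be separated from its diastereomers. Soft enolisation (t-BuMe2SiOTf, Et3N) then turns the acetyl group into the siloxyvinyl group, giving 12, which rearranges on warming. The fallback comes back to the route at 13.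

**Step 15.** The most likely failure is poor facial selectivity in the hydrogen-atom transfer to the planar C5 radical, giving the cis-fused alcohol; reductive deoxygenation back to the alkene is a second risk. The fallback replaces kinetic control at C5 by thermodynamic control. It sets out from 21. The cis-fused alcohol F2 from the opening is oxidised with Dess–Martin periodinane to the cis-fused ketone F3. C5 is then epimerised with DBU in toluene toward the trans-fused ketone, which should be favoured because C6 is then trans to the isopropyl group and its carbonyl can hydrogen-bond to the C4 hydroxyl. The fallback comes back to the route at 23.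

**Step 9.** The most likely failure is Michael-type self-condensation of the potassium dienolate with the α-methylene ketone; less likely is attack of the oxidant from the β face. The fallback is a Rubottom oxidation through an isolated silyl enol ether. It sets out from 15. Me3SiOTf and Et3N would give the trimethylsilyl dienol ether F4. Dimethyldioxirane in acetone at −78 °C epoxidises the electron-rich C9=C10 bond from the α face, and silyl migration gives the 10α-trimethylsilyloxy ketone F5. Citric acid in MeOH removes the trimethylsilyl group and leaves the tertiary triethylsilyl ether. The fallback comes back to the route at 16.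

**Step 12.** The most likely failure is β-hydride elimination or isomerisation of the π-allylpalladium alkoxide to an enone or diene before CO2 is captured; attack at the exocyclic allyl terminus is a second risk. The fallback reaches the same net retention by two SN2 steps without palladium. It sets out from 18. MgBr2·OEt2 opens the epoxide at the allylic C9 with inversion to give the bromohydrin F6. Cs2CO3 under CO2 in DMF then carboxylates the C10 alkoxide, and the carbonate anion displaces the bromide with a second inversion. The fallback comes back to the route at 19.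

**Step 19.** The most likely failure is competing methanolysis of the isovalerate, or acyl migration to the liberated neighbours, during carbonate cleavage. The fallback reverses the order and protects the cis-diol transiently. It sets out from 24. K2CO3 in MeOH (no ester is present at this stage) would give the tetrol F7. Phenylboronic acid engages only the cis-9,10-diol and gives the phenylboronate F8. Acylation with 3-methylbutanoyl chloride and pyridine gives the boronate ester F9, and transesterification with pinacol releases the diol. The fallback comes back to the route at 26.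

## Further compounds

F1 | step 7 | methyl (1R,2S)-1-acetyl-2-[(R)-5-isopropyl-2-methyl-5-(triethylsilyloxy)cyclopent-1-en-1-yl]cyclopropane-1-carboxylate (acetyl cis to cyclopentenyl) | COC(=O)[C@]1(C(C)=O)C[C@H]1C1=C(C)CC[C@@]1(O[Si](CC)(CC)CC)C(C)C
F2 | step 15 | 4β,6β-dihydroxy-5βH-dauc-8(14)-ene-9α,10α-diyl carbonate (cis-fused alcohol) | C=C1[C@H]2OC(=O)O[C@H]2[C@@]3(C)CC[C@@](O)(C(C)C)[C@H]3[C@H](O)C1
F3 | step 15 | 4β-hydroxy-6-oxo-5βH-dauc-8(14)-ene-9α,10α-diyl carbonate (cis-fused ketone) | C=C1[C@H]2OC(=O)O[C@H]2[C@@]3(C)CC[C@@](O)(C(C)C)[C@H]3C(=O)C1
F4 | step 9 | 4β-(triethylsilyloxy)-9-(trimethylsilyloxy)dauca-5,8(14),9-triene | C=C1C(O[Si](C)(C)C)=C[C@@]2(C)CC[C@@](O[Si](CC)(CC)CC)(C(C)C)C2=CC1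
F5 | step 9 | 4β-(triethylsilyloxy)-10α-(trimethylsilyloxy)dauca-5,8(14)-dien-9-one | C=C1C(=O)[C@@H](O[Si](C)(C)C)[C@@]2(C)CC[C@@](O[Si](CC)(CC)CC)(C(C)C)C2=CC1
F6 | step 12 | 9β-bromo-4β-(triethylsilyloxy)dauca-5,8(14)-dien-10α-ol | C=C1[C@H](Br)[C@@H](O)[C@@]2(C)CC[C@@](O[Si](CC)(CC)CC)(C(C)C)C2=CC1
F7 | step 19 | 5αH-dauc-8(14)-ene-4β,6α,9α,10α-tetrol | C=C1[C@@H](O)[C@@H](O)[C@@]2(C)CC[C@@](O)(C(C)C)[C@@H]2[C@@H](O)C1
F8 | step 19 | 5αH-dauc-8(14)-ene-4β,6α,9α,10α-tetrol 9,10-phenylboronate | C=C1[C@H]2OB(c3ccccc3)O[C@H]2[C@@]3(C)CC[C@@](O)(C(C)C)[C@@H]3[C@@H](O)C1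
F9 | step 19 | 5αH-dauc-8(14)-ene-4β,6α,9α,10α-tetrol 6-(3-methylbutanoate) 9,10-phenylboronate | C=C1[C@H]2OB(c3ccccc3)O[C@H]2[C@@]3(C)CC[C@@](O)(C(C)C)[C@@H]3[C@@H](OC(=O)CC(C)C)C1
A1 | alternative 1 | 4β-(tert-butyldimethylsilyloxy)-10,10-ethylenedioxy-1β-methyl-5αH-bicyclo[5.3.0]decan-6-one | O=C1CCCC2(OCCO2)[C@@]3(C)CC[C@H](O[Si](C)(C)C(C)(C)C)[C@H]13
A2 | alternative 1 | cis-decalin hydroxy mesylate (tertiary C6 alcohol, C5 mesylate, C4 silyl ether, C10 dioxolane) | CS(=O)(=O)O[C@H]1[C@@H](O[Si](C)(C)C(C)(C)C)CC[C@]2(C)C3(OCCO3)CCC[C@]12O
A3 | alternative 1 | (S)-Wieland–Miescher ketone | C[C@]12CCC(=O)C=C1CCCC2=O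
A4 | alternative 2 | 9-(tert-butyldimethylsilyloxy)-4β-(triethylsilyloxy)-14-nordauca-5,9-diene | C1=C2[C@](O[Si](CC)(CC)CC)(C(C)C)CC[C@]2(C)C=C(O[Si](C)(C)C(C)(C)C)CC1
A5 | alternative 2 | (E)-alkene-linked 1-(tert-butyldimethylsilyloxy)cyclopropane with a tertiary propargylic triethylsilyl ether | C#C[C@](O[Si](CC)(CC)CC)(C(C)C)CC/C(C)=C/C1(O[Si](C)(C)C(C)(C)C)CC1
A6 | alternative 3 | 10α-(tert-butyldimethylsilyloxy)-6α-(4-methoxybenzyloxy)-5αH-dauc-8(14)-ene-4β,9α-diol | COc1ccc(CO[C@H]2CC(=C)[C@@H](O)[C@@H](O[Si](C)(C)C(C)(C)C)[C@@]3(C)CC[C@@](O)(C(C)C)[C@H]23)cc1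
A7 | alternative 3 | cyclopentane bromo aldehyde (C8 vinyl bromide, C9 aldehyde, C6 4-methoxybenzyl ether, C10 silyl ether, free C4 carbinol) | COc1ccc(CO[C@@H](CC(Br)=C)[C@H]2[C@](O)(C(C)C)CC[C@]2(C)[C@H](O[Si](C)(C)C(C)(C)C)C=O)cc1
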